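Everything rests on cutting ring B from ring A at the ether oxygen and, in the same operation, at C2′–Br. In the 2,4-dibromophenoxy ring the oxygen-bearing C1′ and the brominated C2′ are neighbours, the vicinal pattern left when benzyne takes up a nucleophile at one carbon and an electrophile at the next. One step therefore forms the O–C1′ bond to the crowded oxygen of hexasubstituted ring A (flanked by C–Br and C–O) and the C2′–Br bond, with no transition metal near the ring A bromides. The precursor is the fully substituted 2,3,4-tribromo-5-methoxy-6-(propan-2-yloxy)phenol, its central oxygen masked as an isopropyl ether; C4′–Br and the free hydroxyl follow.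

Key step: step 4

Assumption: 5-bromo-2-hydroxy-3-methoxybenzaldehyde (5-bromo-o-vanillin) is taken as a purchased starting material.

Remarks on the design
- An isopropyl ether is chosen for the central oxygen. It should survive the HBr released when ring B is brominated, is inert to fluoride and to aryl anions, and has no acidic O–CH2–O hydrogens. It is cleaved at the end by BCl3, which is known to prefer isopropyl over methyl aryl ethers.
- The bromine para to the central oxygen comes in with the starting aldehyde. In the later phenol that position is meta to both the free hydroxyl and the methoxy group, so a late bromination there would need forcing conditions. The two positions left are ortho and para to the free hydroxyl and should brominate under neutral conditions.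
- Ring A is fully substituted before the aryne step, so the phenolate can be arylated only on oxygen and the bromine donor cannot brominate it on carbon.

Step 1
Reactants: 1 5-bromo-2-hydroxy-3-methoxybenzaldehyde
Product: 2 5-bromo-3-methoxy-2-(propan-2-yloxy)benzaldehyde
Conditions: 2-bromopropane (2 equiv), K2CO3 (2 equiv), DMF, 60 °C
Reagents that add atoms: 2-bromopropane, CC(C)Br
Why: Williamson ether synthesis, in which the phenolate of 1 (made more acidic by the para bromine and the ortho formyl group) is alkylated on oxygen by the secondary bromide in a polar aprotic solvent, the excess of halide covering loss to E2 elimination.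

Step 2
Reactants: 2 5-bromo-3-methoxy-2-(propan-2-yloxy)benzaldehyde
Product: 4 5-bromo-3-methoxy-2-(propan-2-yloxy)phenol, via aryl formate 3 (not isolated)
Conditions: mCPBA (1.5 equiv), CH2Cl2, 0 °C to rt; aq NaHCO3 wash; then K2CO3 (0.2 equiv), MeOH, rt
Reagents that add atoms: mCPBA (3-chloroperoxybenzoic acid), O=C(OO)c1cccc(Cl)c1
Why: Baeyer–Villiger (Dakin-type) oxidation, in which the aryl group of the Criegee adduct, supported by the ortho alkoxy oxygen, migrates to oxygen to give formate 3, which mild methanolysis should convert into the phenol without touching the ethers or the aryl bromide.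

Step 3
Reactants: 4 5-bromo-3-methoxy-2-(propan-2-yloxy)phenol
Product: 5 2,3,4-tribromo-5-methoxy-6-(propan-2-yloxy)phenol
Conditions: NBS (2.1 equiv), MeCN, 0 °C to rt, dark
Reagents that add atoms: N-bromosuccinimide, O=C1CCC(=O)N1Br
Why: Electrophilic aromatic bromination, in which the two remaining ring hydrogens lie ortho and para to the free hydroxyl group (and para and ortho to the methoxy group), so neutral NBS should fill both while the isopropyl ether is left alone.

Step 4
Reactants: 5 2,3,4-tribromo-5-methoxy-6-(propan-2-yloxy)phenol; 6 2-(trimethylsilyl)phenyl trifluoromethanesulfonate; 7 1,2-dibromo-1,1,2,2-tetrachloroethane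
Product: 11 1,2,3-tribromo-4-(2-bromophenoxy)-6-methoxy-5-(propan-2-yloxy)benzene, via potassium phenolate 8 (not isolated), via benzyne 9 (not isolated), via 2-aryloxyphenylpotassium 10 (not isolated)
Conditions: KH (1.0 equiv), THF, 0 °C; then 18-crown-6 (3 equiv), KF (3 equiv), 7 (2.5 equiv), 6 (1.8 equiv, added over 2 h), THF, 0 °C to rt
Reagents that add atoms: 2-(trimethylsilyl)phenyl trifluoromethanesulfonate (6), C[Si](C)(C)c1ccccc1OS(=O)(=O)C(F)(F)F; 1,2-dibromo-1,1,2,2-tetrachloroethane (7), BrC(Cl)(Cl)C(Cl)(Cl)Br
Why: Fluoride removes the silyl group of 6 and triflate departs to give benzyne 9; the crown-ether-separated phenolate 8 adds through oxygen to the strained triple bond, and the resulting aryl anion 10 takes bromine from 7 by halophilic attack, releasing bromide and tetrachloroethene. The closest known reaction type is the three-component coupling of an aryne with a heteroatom nucleophile and a halogen electrophile (halothiolation and dihalogenation of arynes), here with a phenolate as the nucleophile. No ring is closed and no stereocentre is created. The two aryne carbons are equivalent, so there is no regiochemical choice, and 8 can react only at oxygen because every carbon of ring A is substituted, which also keeps 7 from brominating the nucleophile on carbon. The selectivity that matters is C–Br over C–H formation at C2′: it is secured by the absence of any proton donor (KH deprotonates 5 completely and leaves only H2, and THF is used as an aprotic solvent without acidic hydrogens) and by an excess of 7, which should also outrun bromine transfer from the ring A bromides to 10. Slow addition of 6 keeps benzyne scarce, so that 8 competes well with bromide and fluoride for it and 10 meets 7 before a second aryne.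

Step 5
Reactants: 11 1,2,3-tribromo-4-(2-bromophenoxy)-6-methoxy-5-(propan-2-yloxy)benzene
Product: 12 1,2,3-tribromo-4-(2,4-dibromophenoxy)-6-methoxy-5-(propan-2-yloxy)benzene
Conditions: Br2 (1.5 equiv), AcOH, 40 °C, dark; aq Na2S2O3
Reagents that add atoms: bromine, BrBr
Why: Electrophilic aromatic substitution, for which ring A has no hydrogen left and on ring B the position para to the ether oxygen (C4′) is the most activated and least hindered, the ring being too deactivated for a further bromine once C4′ is filled.

Step 6
Reactants: 12 1,2,3-tribromo-4-(2,4-dibromophenoxy)-6-methoxy-5-(propan-2-yloxy)benzene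
Product: 13 3,4,5-tribromo-2-(2,4-dibromophenoxy)-6-methoxyphenol
Conditions: BCl3 (3 equiv), CH2Cl2, −78 to 0 °C; then H2O
Reagents that add atoms: none
Why: Lewis-acid ether cleavage, in which BCl3 binds the crowded secondary ether oxygen and the isopropyl group leaves as 2-chloropropane, a known selective dealkylation that should leave the aryl methyl ether, the diaryl ether and the aryl bromides intact before aqueous work-up frees the phenol.

Compound list
1 | 5-bromo-2-hydroxy-3-methoxybenzaldehyde | COc1cc(Br)cc(C=O)c1O | starting material
2 | 5-bromo-3-methoxy-2-(propan-2-yloxy)benzaldehyde | COc1cc(Br)cc(C=O)c1OC(C)C | intermediate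
3 | 5-bromo-3-methoxy-2-(propan-2-yloxy)phenyl formate | COc1cc(Br)cc(OC=O)c1OC(C)C | intermediate
4 | 5-bromo-3-methoxy-2-(propan-2-yloxy)phenol | COc1cc(Br)cc(O)c1OC(C)C | intermediate
5 | 2,3,4-tribromo-5-methoxy-6-(propan-2-yloxy)phenol | COc1c(Br)c(Br)c(Br)c(O)c1OC(C)C | intermediate
6 | 2-(trimethylsilyl)phenyl trifluoromethanesulfonate | C[Si](C)(C)c1ccccc1OS(=O)(=O)C(F)(F)F | starting material
7 | 1,2-dibromo-1,1,2,2-tetrachloroethane | BrC(Cl)(Cl)C(Cl)(Cl)Br | starting material
8 | potassium 2,3,4-tribromo-5-methoxy-6-(propan-2-yloxy)phenolate | COc1c(Br)c(Br)c(Br)c([O-])c1OC(C)C.[K+] | intermediate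
9 | benzyne (1,2-didehydrobenzene) | C1=CC=CC#C1 | intermediate
10 | {2-[2,3,4-tribromo-5-methoxy-6-(propan-2-yloxy)phenoxy]phenyl}potassium | COc1c(Br)c(Br)c(Br)c(Oc2ccccc2[K])c1OC(C)C | intermediate
11 | 1,2,3-tribromo-4-(2-bromophenoxy)-6-methoxy-5-(propan-2-yloxy)benzene | COc1c(Br)c(Br)c(Br)c(Oc2ccccc2Br)c1OC(C)C | intermediate
12 | 1,2,3-tribromo-4-(2,4-dibromophenoxy)-6-methoxy-5-(propan-2-yloxy)benzene | COc1c(Br)c(Br)c(Br)c(Oc2ccc(Br)cc2Br)c1OC(C)C | intermediate
13 | 3,4,5-tribromo-2-(2,4-dibromophenoxy)-6-methoxyphenol | COc1c(O)c(Oc2ccc(Br)cc2Br)c(Br)c(Br)c1Br | target

Total step count: 6. Longest linear sequence: 6 steps (1 to 13); 6 and 7 are purchased.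

The three steps most likely to fail, riskiest first, each with its fallback:

Most at risk is step 4, the key step. The hindered, weakly nucleophilic phenolate may lose the race for benzyne to bromide or fluoride, or anion 10 may be protonated before it meets the bromine donor, so that the bromine-free phenyl ether accumulates. The fallback for step 4 sets out from 5. The phenol is arylated on oxygen (KOH, H2O/1,4-dioxane, 80 °C) with bis(2,4-dibromophenyl)iodonium chloride F1, which would be prepared from 1,3-dibromobenzene and (IO)2SO4 in H2SO4 and precipitated as the chloride. Ligand coupling at trivalent iodine is a standard way to polybrominated diphenyl ethers, including those from ortho,ortho-disubstituted phenols. It would transfer the complete 2,4-dibromophenyl ring and expel 2,4-dibromo-1-iodobenzene. The route is rejoined at 12, so steps 4 and 5 are bypassed.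

Second is step 5. Electrophilic substitution on ring B, deactivated by its own bromine and by the electron-poor aryloxy group, may be slow, and the acid that builds up may begin to strip the isopropyl group before bromination is complete. The fallback for step 5 sets out from 11. The isopropyl group is removed first (BCl3, CH2Cl2, as in step 6) to give 3,4,5-tribromo-2-(2-bromophenoxy)-6-methoxyphenol F2. With no acid-labile group left, this phenol is brominated under strongly activating conditions (NBS, CF3CO2H, rt), followed by a reductive Na2S2O3 work-up to reverse any ipso-bromination of the fully substituted phenol ring. This arrives directly at 13.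

Third is step 2. In the Criegee adduct, hydride migration may compete with aryl migration, because the migrating ring carries a meta bromine and its ortho alkoxy group is twisted out of conjugation; the benzoic acid would then form in place of the formate. The fallback for step 2 sets out from 2. Addition of MeMgBr (THF, 0 °C) gives racemic 1-[5-bromo-3-methoxy-2-(propan-2-yloxy)phenyl]ethan-1-ol F3, and oxidation with MnO2 (CH2Cl2) gives 1-[5-bromo-3-methoxy-2-(propan-2-yloxy)phenyl]ethan-1-one F4. Baeyer–Villiger oxidation of this ketone (mCPBA, catalytic CF3CO2H, CH2Cl2), in which aryl migrates far more readily than methyl, gives 5-bromo-3-methoxy-2-(propan-2-yloxy)phenyl acetate F5. Methanolysis (K2CO3, MeOH) returns to 4.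

Further compounds
F1 | step 4 | bis(2,4-dibromophenyl)iodonium chloride | Brc1ccc([I+]c2ccc(Br)cc2Br)c(Br)c1.[Cl-]
F2 | step 5 | 3,4,5-tribromo-2-(2-bromophenoxy)-6-methoxyphenol | COc1c(O)c(Oc2ccccc2Br)c(Br)c(Br)c1Br
F3 | step 2 | 1-[5-bromo-3-methoxy-2-(propan-2-yloxy)phenyl]ethan-1-ol (racemic) | COc1cc(Br)cc(C(C)O)c1OC(C)C
F4 | step 2 | 1-[5-bromo-3-methoxy-2-(propan-2-yloxy)phenyl]ethan-1-one | COc1cc(Br)cc(C(C)=O)c1OC(C)C
F5 | step 2 | 5-bromo-3-methoxy-2-(propan-2-yloxy)phenyl acetate | COc1cc(Br)cc(OC(C)=O)c1OC(C)C
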